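All runs were computed for an exercise; scatter was added.

- Slowness marks the late part of the winter flask: from 80.0 min to 120 min target gains 0.5 percentage points, while substrate loses 12 points.

| flask | substrate | reagent | temperature | remark | time |
|---|---|---|---|---|---|
| winter | 0.10 M | 0.095 M | 100 °C | the very flask that is asked about, followed so far |  |
| noon | 0.10 M | 0.048 M | 106 °C | run made earlier |  |
| flask | 0.10 M | 0.0950 M | 100 °C |  | 3.0 h |

| run | time / min | target / % | substrate / % |
|---|---|---|---|
| winter | 10.0 | 7.2 | 83.1 |
| winter | 25.0 | 14.1 | 64.9 |
| winter | 50.0 | 19.3 | 45.3 |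
| winter | 80.0 | 22.1 | 30.1 |
| winter | 120 | 22.6 | 18.5 |
| noon | 5.00 | 3.5 | 92.7 |
| noon | 10.0 | 6.0 | 86.1 |
| noon | 20.0 | 9.7 | 76.2 |
| noon | 30.0 | 11.5 | 67.9 |
| noon | 60.0 | 12.9 | 51.7 |

(each reading ± 0.3 percentage points)

- Tuesday's: change nothing and wait 3.0 h more
- Thursday's: at 3.0 h add reagent, 50.0% of the amount charged, then wait 3.0 h
- Friday's: at 3.0 h raise the temperature by 25 K, then wait 3.0 h
- Monday's: at 3.0 h take out 90% of the released group then present, then wait 3.0 h

- additions leave the volume as it is

1. target, in percent of the substrate first charged, at 3.0 h
2. which option adds most target ("none" when 2 percentage points or less is all one gets) (Tuesday's / Thursday's / Friday's / Monday's / none)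
3. target present, in percent of the substrate first charged, after Tuesday's
4. target present, in percent of the substrate first charged, after Monday's

- The first way treats the last target reading as the large term and computes a correction. The late selectivity factor, target gained per substrate lost, reads 0.0431, though each reading scatters by 0.3 points. Substrate falls over that interval at 0.0122 min⁻¹, so it should stand near 8.91% at 3.0 h. The correction is then 0.41 points, and target comes to 23.0%.
- The second way uses the plateau ratio: target at the last reading divided by reagent charged, each as a fraction of the substrate charge. The winter flask reads 0.238 and the noon run reads 0.269. Applied to the winter charge, the noon ratio gives 25.5%.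
- The two ways part by 2.5 points. The second cheats: it carries a run at 106 °C with 0.048 M of reagent into a flask at 100 °C with 0.0950 M, whereas the first stays with the winter readings. So the reckoning here commits to 23.0%, and it keeps 0.238 as the ratio for 100 °C.
- Tuesday's should add about 0.38 points, less than the margin of 2 points. No reading shows reagent, so this reckoning sets no figure on the other options.
- The forecast gives 22.9% for now, 23% after Tuesday's, 23% after Monday's, and none as best, on the ground that “By 3 h the reagent is essentially gone”.
- The flask gives 23.4% at 3.0 h, and the best option is Friday's, which adds 6.7 points.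

    intermediate ⇌ target (K = 4.20, k = 2.00 min⁻¹, Ea = 110 kJ mol⁻¹, ΔH = −8.00 kJ mol⁻¹)
    substrate + reagent → intermediate + released group (k = 0.200 M⁻¹ min⁻¹, Ea = 95.0 kJ mol⁻¹)
    substrate + intermediate → side product (k = 0.880 M⁻¹ min⁻¹, Ea = 67.0 kJ mol⁻¹)
    intermediate ⇌ isomer of the product (K = 3.00, k = 1.20 min⁻¹, Ea = 112 kJ mol⁻¹, ΔH = −57.0 kJ mol⁻¹)
    (constants at 100 °C)

- At 3.00 h the flask still holds 28.6% of its reagent and 9.95% of its substrate, while Tuesday's adds 0.036 points. Carried to a neighbour charged with 0.16 M of reagent, the ratio 0.238 gives 38.1% target, and that neighbour holds 33.9%.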